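**Retrosynthetic overview**
1. Last bond made: the C6'–O bond of ring A (the second phenol of the 2-acylresorcinol), from mono-phenol ketone 7 by a one-pot ketone-directed C–H borylation/oxidation (net C–H hydroxylation).
2. C7–C8 of the chain: from terminal alkene 4 and eugenol 5 by cross-metathesis, with hydrogenation in the same pot.
3. C2–C3 of the chain: from the O,C-dianion of 2'-hydroxyacetophenone 1 and 6-bromohex-1-ene 2.
4. No ring is formed: ring A (the acylphenol ring) is bought in 1 and ring B (the guaiacol ring) in 5.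

Assumption: the target has no stereocentre and is achiral, so there is no enantiomer to select; the only stereo-element on the way (alkene geometry of 6) is erased by hydrogenation.

Bpin = 4,4,5,5-tetramethyl-1,3,2-dioxaborolan-2-yl. Ring A positions: C1' carries the acyl group, C2' the oxygen already present, C6' the oxygen to be introduced.

**Step 1**
Reactants: 1 2'-hydroxyacetophenone; 2 6-bromohex-1-ene
Product: 4 1-(2-hydroxyphenyl)oct-7-en-1-one, via dilithium dianion 3 (not isolated)
Conditions: 1 (1.3 equiv), LiN(iPr)2 (2.7 equiv), THF, −78 → 0 °C; then DMPU (4 equiv), 2 (1.0 equiv), −78 °C → rt; 1 M HCl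
Reagents that add atoms: none
Why: Enolate C-alkylation (SN2) of the O,C-dianion 3: the enolate carbon is by far the most nucleophilic site, the chelated lithium phenoxide is not alkylated, DMPU loosens the aggregate for the unactivated primary bromide, and keeping the ketone in excess limits proton transfer to the product and hence dialkylation.

**Step 2**
Reactants: 4 1-(2-hydroxyphenyl)oct-7-en-1-one; 5 eugenol (4-allyl-2-methoxyphenol)
Product: 7 1-(2-hydroxyphenyl)-9-(4-hydroxy-3-methoxyphenyl)nonan-1-one, via cross-metathesis alkene 6 (not isolated)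
Conditions: 5 (3 equiv), second-generation Grubbs catalyst (H2IMes)(PCy3)Cl2Ru=CHPh (3 mol%), 1,4-benzoquinone (10 mol%), CH2Cl2, 40 °C, Ar sweep; then evaporate, EtOAc, 10% Pd/C, H2 (1 atm), rt
Reagents that add atoms: none
Why: Olefin cross-metathesis of two unhindered terminal alkenes is driven by loss of ethene, the threefold excess of cheap 5 pushes 4 statistically into the cross product (about 75%), benzoquinone quenches the ruthenium hydrides that would migrate the allyl double bond and shorten the chain, and hydrogenation over Pd/C then saturates the disubstituted alkene of 6 (either geometry) much faster than the hydrogen-bonded aryl ketone.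

**Step 3**
Reactants: 7 1-(2-hydroxyphenyl)-9-(4-hydroxy-3-methoxyphenyl)nonan-1-one
Product: 11 1-(2,6-dihydroxyphenyl)-9-(4-hydroxy-3-methoxyphenyl)nonan-1-one (target), via bis(boryl ether) 8 (not isolated), via arylboronate 9 (not isolated), via tris(boryl ether) 10 (not isolated)
Conditions: HBpin (2.2 equiv), octane, rt → 50 °C (H2 off); then [Ir(OMe)(cod)]2 (2.5 mol%), AsPh3 (10 mol%), B2pin2 (1.2 equiv), 120 °C, 16 h; then THF, Me3NO·2H2O (3 equiv), rt; aq. NH4Cl
Reagents that add atoms: trimethylamine N-oxide, C[N+](C)(C)[O-]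
Why: Proposed new method: a one-pot ketone-directed C–H borylation/oxidation that installs the second ortho oxygen of a 2-hydroxyaryl alkyl ketone while a second, electron-rich phenol ring is present — HBpin first turns both O–H groups into O–Bpin ethers (no acidic protons, no O–H···O=C lock, and the opposed C=O and C–O dipoles should favour the rotamer with the carbonyl oxygen next to C6'–H), the ligand-poor trivalent iridium tris(boryl) formed from [Ir(OMe)(cod)]2/AsPh3 binds the carbonyl oxygen and cleaves only the adjacent C6'–H through a five-membered iridacycle (ring B has no donor group and only hindered C–H bonds), C–B reductive elimination gives 9, and the N-oxide then converts C–B into C–O by 1,2-aryl shift from boron to oxygen without oxidising the guaiacol or risking Dakin cleavage, the closest known reaction types being the Ir/AsPh3 ortho-borylation of simple aryl ketones and the borylation/oxidation phenol synthesis with phenol O–H masked in the flask as O–Bpin, neither of which, as far as I know, has been used to build a 2,6-dioxygenated aryl ketone.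

**Compound list**
1 | 2'-hydroxyacetophenone (1-(2-hydroxyphenyl)ethanone) | CC(=O)c1ccccc1O | starting material
2 | 6-bromohex-1-ene | C=CCCCCBr | starting material
3 | dilithium 2-(1-oxidoethenyl)phenolate (O,C-dianion of 1) | [Li+].[Li+].[O-]C(=C)c1ccccc1[O-] | intermediate (not isolated)
4 | 1-(2-hydroxyphenyl)oct-7-en-1-one | C=CCCCCCC(=O)c1ccccc1O | intermediate
5 | eugenol (4-allyl-2-methoxyphenol) | COc1cc(CC=C)ccc1O | starting material
6 | (E)-1-(2-hydroxyphenyl)-9-(4-hydroxy-3-methoxyphenyl)non-7-en-1-one (E major, some Z) | COc1cc(C/C=C/CCCCCC(=O)c2ccccc2O)ccc1O | intermediate (not isolated)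
7 | 1-(2-hydroxyphenyl)-9-(4-hydroxy-3-methoxyphenyl)nonan-1-one | COc1cc(CCCCCCCCC(=O)c2ccccc2O)ccc1O | intermediate
8 | 9-[3-methoxy-4-(Bpin-oxy)phenyl]-1-[2-(Bpin-oxy)phenyl]nonan-1-one (bis O-Bpin ether of 7) | COc1cc(CCCCCCCCC(=O)c2ccccc2OB2OC(C)(C)C(C)(C)O2)ccc1OB1OC(C)(C)C(C)(C)O1 | intermediate (not isolated)
9 | 9-[3-methoxy-4-(Bpin-oxy)phenyl]-1-[2-(Bpin-oxy)-6-(Bpin)phenyl]nonan-1-one | COc1cc(CCCCCCCCC(=O)c2c(B3OC(C)(C)C(C)(C)O3)cccc2OB2OC(C)(C)C(C)(C)O2)ccc1OB1OC(C)(C)C(C)(C)O1 | intermediate (not isolated)
10 | 1-[2,6-bis(Bpin-oxy)phenyl]-9-[3-methoxy-4-(Bpin-oxy)phenyl]nonan-1-one (tris O-Bpin ether of 11) | COc1cc(CCCCCCCCC(=O)c2c(OB3OC(C)(C)C(C)(C)O3)cccc2OB2OC(C)(C)C(C)(C)O2)ccc1OB1OC(C)(C)C(C)(C)O1 | intermediate (not isolated)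
11 | 1-(2,6-dihydroxyphenyl)-9-(4-hydroxy-3-methoxyphenyl)nonan-1-one | COc1cc(CCCCCCCCC(=O)c2c(O)cccc2O)ccc1O | target

**Total step count:** 3. **Longest linear sequence:** 3 steps (1 → 4 → 7 → 11).

**Steps most likely to fail**

Step 3 (the proposed new step). The 2'-substituent may slow the directed iridacycle formation enough for undirected borylation at the unhindered C4'/C5' of ring A to compete, and the HBpin released at 120 °C may hydroborate the ketone. The fallback uses only known chemistry; it sets out from 2 and 5 together with bought 2',6'-dihydroxyacetophenone and comes back to the route at 11. Benzylation (BnBr, K2CO3, DMF) gives 1-[2,6-bis(benzyloxy)phenyl]ethanone F1. LiN(iPr)2 in THF at −78 °C converts it into lithium 1-[2,6-bis(benzyloxy)phenyl]ethen-1-olate F2, which is alkylated by 2 (DMPU) to 1-[2,6-bis(benzyloxy)phenyl]oct-7-en-1-one F3. Cross-metathesis with 5 under the conditions of step 2 gives (E)-1-[2,6-bis(benzyloxy)phenyl]-9-(4-hydroxy-3-methoxyphenyl)non-7-en-1-one F4. Hydrogenation over Pd/C (H2, EtOAc/MeOH) then saturates the alkene and cleaves both benzyl ethers in one operation to give 11.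

Step 2. Double-bond migration of the allylarene before metathesis would give a chain-shortened homologue that is hard to separate, and the statistical product distribution may make purification poor. The fallback replaces metathesis by a Wittig olefination, which fixes the chain length; it sets out from 4 and comes back at 6, which is then hydrogenated as in step 2. Lemieux–Johnson cleavage of 4 (OsO4 cat., NaIO4, 2,6-lutidine, dioxane/H2O) gives 7-(2-hydroxyphenyl)-7-oxoheptanal F5. Bought homovanillyl alcohol is converted with CBr4/PPh3 (CH2Cl2, 0 °C) into 4-(2-bromoethyl)-2-methoxyphenol F6, and heating with PPh3 in MeCN gives [2-(4-hydroxy-3-methoxyphenyl)ethyl]triphenylphosphonium bromide F7. NaN(SiMe3)2 (2 equiv per F7, THF, −78 → 0 °C) gives the phenoxide ylide sodium 2-methoxy-4-[2-(triphenylphosphoranylidene)ethyl]phenolate F8, used in 2.2-fold excess because the phenol of F5 consumes one equivalent. Its reaction with F5 gives 6 (Z-rich, which is irrelevant).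

Step 1. Dialkylation, O-alkylation or low conversion of the dianion may occur. The fallback switches to azaenolate chemistry, which monoalkylates methyl ketones cleanly; it sets out from 1 and comes back at 4. Condensation with 1,1-dimethylhydrazine (EtOH, reflux) gives (E)-2-[1-(2,2-dimethylhydrazinylidene)ethyl]phenol F9. LiN(iPr)2 (2.2 equiv, THF, 0 °C) gives the dilithium phenolate-azaenolate F10, which is alkylated by 2 to (E)-2-[1-(2,2-dimethylhydrazinylidene)oct-7-en-1-yl]phenol F11. Hydrolysis with aqueous oxalic acid/THF returns 4.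

**Further compounds**
F1 | step 3 | 1-[2,6-bis(benzyloxy)phenyl]ethanone | CC(=O)c1c(OCc2ccccc2)cccc1OCc1ccccc1
F2 | step 3 | lithium 1-[2,6-bis(benzyloxy)phenyl]ethen-1-olate | [Li+].[O-]C(=C)c1c(OCc2ccccc2)cccc1OCc1ccccc1
F3 | step 3 | 1-[2,6-bis(benzyloxy)phenyl]oct-7-en-1-one | C=CCCCCCC(=O)c1c(OCc2ccccc2)cccc1OCc1ccccc1
F4 | step 3 | (E)-1-[2,6-bis(benzyloxy)phenyl]-9-(4-hydroxy-3-methoxyphenyl)non-7-en-1-one | COc1cc(C/C=C/CCCCCC(=O)c2c(OCc3ccccc3)cccc2OCc2ccccc2)ccc1O
F5 | step 2 | 7-(2-hydroxyphenyl)-7-oxoheptanal | O=CCCCCCC(=O)c1ccccc1O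
F6 | step 2 | 4-(2-bromoethyl)-2-methoxyphenol | COc1cc(CCBr)ccc1O
F7 | step 2 | [2-(4-hydroxy-3-methoxyphenyl)ethyl]triphenylphosphonium bromide | COc1cc(CC[P+](c2ccccc2)(c2ccccc2)c2ccccc2)ccc1O.[Br-]
F8 | step 2 | sodium 2-methoxy-4-[2-(triphenylphosphoranylidene)ethyl]phenolate | COc1cc(CC=P(c2ccccc2)(c2ccccc2)c2ccccc2)ccc1[O-].[Na+]
F9 | step 1 | (E)-2-[1-(2,2-dimethylhydrazinylidene)ethyl]phenol | C/C(=N\N(C)C)c1ccccc1O
F10 | step 1 | dilithium phenolate-azaenolate of F9 | [Li+].[Li+].C=C([N-]N(C)C)c1ccccc1[O-]
F11 | step 1 | (E)-2-[1-(2,2-dimethylhydrazinylidene)oct-7-en-1-yl]phenol | C=CCCCCC/C(=N\N(C)C)c1ccccc1O
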